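The numbers in the tables were generated by integration with constants of no real substance, noise included.

3 questions stand on this flask, and one quantity can serve them.

| flask | starting material | gas phase | free catalyst | remark | time |
|---|---|---|---|---|---|
| alpha | 1.5 M | 200 mM (held) | 21 mM | run made earlier |  |
| gamma | 1.5 M | 200 mM (held) | 33 mM | run made earlier |  |
| beta | 0.75 M | 200 mM (held) | 15 mM | run made earlier |  |
| flask | 1.5 M | 200 mM (held) | 15 mM |  | 10 d |

| run | time / d | product / % |
|---|---|---|
| alpha | 1.04 | 12.2 |
| alpha | 2.08 | 23.4 |
| alpha | 3.00 | 29.2 |
| alpha | 4.00 | 34.3 |
| alpha | 5.00 | 39.9 |
| alpha | 6.00 | 42.1 |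
| gamma | 1.04 | 14.3 |
| gamma | 2.08 | 24.0 |
| gamma | 3.00 | 31.4 |
| gamma | 4.00 | 36.4 |
| gamma | 5.00 | 40.5 |
| gamma | 6.00 | 43.8 |
| beta | 1.25 | 17.3 |
| beta | 2.50 | 28.6 |
| beta | 4.00 | 37.3 |
| beta | 5.00 | 43.2 |
| beta | 6.00 | 45.6 |

(each reading ± 0.5 percentage points)

- at the start none of the gas phase is in solution

- noon: doubling the saturation concentration of gas phase, all else as stated
- dusk: doubling the transfer coefficient of the gas phase, all else as stated
- autumn: doubling the amount of free catalyst, all else as stated

1. the product standing at 10 d, as a percentage of the starting material charged
2. the change that raises the amount of product at 10 d, in percent of the starting material charged most ("none" if none brings more than 2 percentage points) (noon / dusk / autumn / none)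
3. amount of product at 10 d, in percent of the starting material charged, after dusk

Take the exposure: the natural logarithm of the charge over the fraction of it still left, a pseudo-first-order clock that adds up along a run. Read it off the runs. From 3.00 d to 6.00 d the time doubles, and the alpha run gains 0.201 of exposure, the gamma run 0.199, although gamma holds more free catalyst. The alpha run stands at 0.509 at 5.00 d, so one more doubling, if it gains the same, gives 0.710.

Object that this flask holds less free catalyst than alpha. From alpha to gamma, the exposure at 5.00 d moved by 0.0100, so subtract that step once. It is a rough step, a difference of 0.6 percentage points between readings that scatter by 0.5 points. This gives my estimate of the flask's exposure at 10 d, 0.700, which means 50.3 % product.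

Object next that the gain per doubling is not constant: alpha gained 0.136 from 1.04 d to 2.08 d, less than 0.201 later. Keep the estimate, with its doubt pointing upward.

Now the changes. If the rate follows the dissolved gas, doubling the saturation doubles the exposure, giving 75.3 % product. Autumn looks weaker: from alpha to gamma the free catalyst rose by a factor 1.57, and the exposure at 5.00 d moved by 0.0100. The beta run, with half the starting material and less free catalyst, reaches 0.566 at 5.00 d, more than alpha, but two settings differ there, so take it as a hint for the gas and no proof. Choose noon, and place dusk between 50.3 % and 75.3 % product, without a sharper reckoning.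

The forecast gives 46 %, noon and 51 % after dusk, holding that “the catalyst is dying or product-inhibited”.

The flask gives 50.2 %, with noon best and 56.9 % after dusk; at 10.0 d its free catalyst stands at 6.81 % of the charge and its spent catalyst at 93.2 %.

    starting material + dissolved gas + free catalyst → free catalyst + product (k = 7.80 /M²/h)
    gas phase ⇌ dissolved gas, rate k2*(csat - [dissolved gas]) (kL = 0.0900 /h)
    2 free catalyst → spent catalyst (k = 1.90 /M/h)

Double the exposure 0.700 for the noon flask: the gain over this flask comes to 25 points. The noon flask gains 27 points.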